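The bath stands at 5 °C, and the flasks differ in one setting, the loading of free enzyme, which turns substrate into product. Neither earlier run stood at that temperature: green ran colder, blue warmer and with more free enzyme than eta.

in all of them: substrate 0.20 M
- green: free enzyme 0.0038 mol%; temperature 0 °C; run made earlier
- blue: free enzyme 0.046 mol%; temperature 11 °C; run made earlier
- epsilon: free enzyme 0.006 mol%; temperature 5 °C; time 8.0 min
- gamma: free enzyme 0.005 mol%; temperature 5 °C; time 8.0 min
- theta: free enzyme 0.01 mol%; temperature 5 °C; time 8.0 min
- eta: free enzyme 0.03 mol%; temperature 5 °C; time 8.0 min
- alpha: free enzyme 0.003 mol%; temperature 5 °C; time 8.0 min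

| run | time / min | product / % |
|---|---|---|
| green | 1.00 | 5.8 |
| green | 3.00 | 14.5 |
| green | 5.00 | 20.9 |
| green | 8.00 | 28.3 |
| blue | 2.00 | 65.0 |
| blue | 4.00 | 81.3 |
| blue | 6.00 | 88.7 |
| blue | 8.00 | 92.5 |

(each reading ± 1 percentage point)

* all flasks from highest to lowest amount of product, in percent of the substrate charged, at 8.0 min (epsilon / gamma / theta / eta / alpha)
* the same order at 30 min (epsilon / gamma / theta / eta / alpha)
* the amount of product, in percent of the substrate charged of the flask you put first, at 8.0 min
* the amount of product, in percent of the substrate charged of the flask you put last, at 8.0 min

The reckoning here solves each end of the series from its nearer run and joins the ends with one number. With x the fraction converted and L = −ln(fraction of substrate left), product inhibition is taken as a brake of 8, so that S grows in proportion to loading × time: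

S = 9L − 8x
green at 8.00 min: S = 0.730
blue at 4.00 min: S = 8.59
S per loading × time, blue over green: 1.94

Spreading that ratio evenly over the degrees gives 1.35, the bath factor: how much faster a given loading works at 5 °C than in green. From 5 °C up to blue remains 1.44.

A flask's green minutes are its time × its loading / green's loading × the bath factor; blue minutes are reckoned alike, dividing by the remaining factor.

alpha: 8.54 min green minutes; green's last slope continued gives 29.6%
eta: 3.63 min blue minutes; the chord between blue's first two readings gives 78.3%

At one bath and one time, eta has the highest loading and alpha the lowest. The bath stays untouched: on this reckoning from the readings, speed per loading stands twice as high in blue as in green.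

The forecast gives eta > theta > epsilon > gamma > alpha at 8.0 min and eta > theta > epsilon > gamma > alpha at 30 min, with top 80% and low 30%: “Nothing in the data suggests a non-monotonic effect of enzyme loading, so more enzyme means more product at both times.” Its top stands above the chord here.

The flasks give eta > theta > epsilon > gamma > alpha at 8.0 min and eta > theta > epsilon > gamma > alpha at 30 min, with eta at 79.0% and alpha at 29.1%.

    substrate + free enzyme → product + free enzyme, rate k1*[substrate]*[free enzyme]/(1 + ([substrate]/Km1) + ([product]/Kp1)) (0.550 M, 18.2 mM, k = 359 M⁻¹ s⁻¹, Ea = 40.0 kJ mol⁻¹)
    free enzyme → unfolded enzyme (k = 1.73 × 10⁻⁵ s⁻¹, Ea = 240 kJ mol⁻¹)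
    (constants at 5 °C)

Alpha's 8.54 min of green minutes lie just past green's 28.3% at 8.00 min, and alpha holds 29.1% of product at 8.0 min. The neighbouring flask is alpha itself, read at 2.0 min. The same bath factor gives it 2.14 min green minutes, and the chord between green's readings at 1.00 min and 3.00 min gives 10.7%. That flask holds 88.0% of substrate and 12.0% of product.

Readings and results were computed with constants of no real substance, and the scatter is random.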